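Ring A is numbered C1 (ketone), C2 (allyl), C3, C4 (quaternary, OMe), C5 (OMe), C6, with C7 and C8 in the side chain. Everything rests on cutting C3–C4 and C5–C6: the oxygenated quaternary carbon C4, flanked by C7 and by C5 at the carboxyl oxidation level, is read as the α-carbon of an α-hydroxy acid, and C3–C2–C1–C6 as an allyl-substituted methyl vinyl ketone. The acid is held as cis-tert-butyl dioxolanone 11, which already carries the C7 stereocentre and the silyl-protected aryl group. In one operation its enolate adds to enone 13 anti to tert-butyl, fixing C4, and the methyl-side ketone enolate then acylates on the lactone, closing ring A and releasing pivalaldehyde.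

Key step: step 9

Remarks on the chemistry
- Positions are given in the ring-A numbering above; the IUPAC names use their own locants.
- The stereochemical bookkeeping was checked and no structure needed correcting. Compound 11 is the (2R,5R)-cis dioxolanone with (R)-C7. It requires (2R,3S)-3-methylmalate, hence diethyl (R)-malate. Attack anti to tert-butyl gives (4R)-16.
- The C4 descriptor becomes S in 19–21 only because C3 turns sp2; there is no inversion.
- Compounds 15–18 are C2-epimer mixtures, which does not matter because C2 becomes sp2 in step 11. Compound 16 is drawn as the diketone although it should be largely enolised.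

Step 1
Reactants: 1 diethyl (2R)-2-hydroxybutanedioate (diethyl (R)-malate)
Product: 2 diethyl (2R,3S)-2-hydroxy-3-methylbutanedioate
Conditions: LiN(i-Pr)2 (2.2 equiv), THF, −78 → −20 °C; MeI, −78 → 0 °C; AcOH
Reagents that add atoms: iodomethane, CI
Why: Fráter–Seebach alkylation: the chelated lithium alkoxide–enolate dianion is methylated on the face away from the ester substituent of the carbinol carbon, which should give mainly the anti (3S) product and so sets the methyl-bearing centre that becomes C7, while the (2R) carbinol is retained.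

Step 2
Reactants: 2 diethyl (2R,3S)-2-hydroxy-3-methylbutanedioate
Product: 3 (2R,3S)-2-hydroxy-3-methylbutanedioic acid
Conditions: KOH (2.5 equiv), H2O–EtOH, 0 → 23 °C; HCl to pH 1
Reagents that add atoms: potassium hydroxide, [K+].[OH-]
Why: Ester saponification by acyl–oxygen cleavage; at this temperature the C3–H next to a carboxylate is not acidic enough to epimerise.

Step 3
Reactants: 3 (2R,3S)-2-hydroxy-3-methylbutanedioic acid; 4 2,2-dimethylpropanal (pivalaldehyde)
Product: 5 (2S)-2-[(2R,4R)-2-tert-butyl-5-oxo-1,3-dioxolan-4-yl]propanoic acid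
Conditions: TsOH·H2O (cat.), H2SO4 (cat.), pentane, reflux, water separator; recrystallisation
Reagents that add atoms: none
Why: Acid-catalysed acetalisation of the α-hydroxy acid unit closes the five-membered dioxolanone in preference to the six-membered ring through the other carboxyl group, and under equilibrating conditions the new acetal centre should settle mainly cis (2R) to the ring substituent, the cis isomer being purified by crystallisation.

Step 4
Reactants: 5 (2S)-2-[(2R,4R)-2-tert-butyl-5-oxo-1,3-dioxolan-4-yl]propanoic acid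
Product: 6 (2R,5R)-2-tert-butyl-5-[(2R)-1-hydroxypropan-2-yl]-1,3-dioxolan-4-one
Conditions: BH3·THF (1.1 equiv), THF, −10 → 0 °C; MeOH
Reagents that add atoms: none
Why: Chemoselective borane reduction of a carboxylic acid through its acyloxyborane, which is far faster than reduction of the acetal lactone.

Step 5
Reactants: 6 (2R,5R)-2-tert-butyl-5-[(2R)-1-hydroxypropan-2-yl]-1,3-dioxolan-4-one
Product: 7 (2R,5R)-2-tert-butyl-5-[(2S)-1-iodopropan-2-yl]-1,3-dioxolan-4-one
Conditions: I2, PPh3, imidazole, CH2Cl2, 0 → 23 °C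
Reagents that add atoms: iodine, II
Why: Appel-type iodination of the primary alcohol via an alkoxyphosphonium iodide under buffered, non-acidic conditions, run on crude 6 so that the hydroxyl has no time to translactonise onto the dioxolanone carbonyl.

Step 6
Reactants: 8 4-bromo-2-methoxyphenol
Product: 9 (4-bromo-2-methoxyphenoxy)tri(propan-2-yl)silane
Conditions: i-Pr3SiCl, imidazole, DMF, 23 °C
Reagents that add atoms: chlorotri(propan-2-yl)silane, CC(C)[Si](Cl)(C(C)C)C(C)C
Why: Standard silylation of a phenol; the bulky triisopropylsilyl ether tolerates the organozinc, amide-base, hydride and peroxide steps that follow and is removed at the end by fluoride.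

Step 7
Reactants: 7 (2R,5R)-2-tert-butyl-5-[(2S)-1-iodopropan-2-yl]-1,3-dioxolan-4-one; 9 (4-bromo-2-methoxyphenoxy)tri(propan-2-yl)silane
Product: 11 (2R,5R)-2-tert-butyl-5-[(2R)-1-(3-methoxy-4-triisopropylsilyloxyphenyl)propan-2-yl]-1,3-dioxolan-4-one, via alkylzinc iodide 10 (not isolated)
Conditions: Zn dust, I2 (cat.), DMF, 23 °C; then 9, Pd2(dba)3 (cat.), SPhos (cat.), 23 → 40 °C
Reagents that add atoms: none
Why: Negishi coupling: zinc insertion into the primary C–I bond gives a lactone-tolerant alkylzinc iodide with no β-leaving group, and a zerovalent palladium catalyst with a bulky biarylphosphine should couple it with the aryl bromide faster than β-hydride elimination, without touching any stereocentre.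

Step 8
Reactants: 12 hex-5-en-2-one
Product: 13 3-methylidenehex-5-en-2-one
Conditions: (CH2O)n, i-Pr2NH·CF3CO2H (1 equiv), CF3CO2H (cat.), THF, reflux; distilled, kept cold with BHT
Reagents that add atoms: formaldehyde (as paraformaldehyde), C=O
Why: Mannich-type α-methylenation (aminomethylation followed by loss of the amine) proceeds through the more substituted enol under acid catalysis, which should place the methylene group at C3 and not on the methyl group.

Step 9
Reactants: 11 (2R,5R)-2-tert-butyl-5-[(2R)-1-(3-methoxy-4-triisopropylsilyloxyphenyl)propan-2-yl]-1,3-dioxolan-4-one; 13 3-methylidenehex-5-en-2-one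
Product: 16 (4R)-4-hydroxy-4-[(2R)-1-(3-methoxy-4-triisopropylsilyloxyphenyl)propan-2-yl]-6-(prop-2-en-1-yl)cyclohexane-1,3-dione (C6 epimers), via lithium enolate 14 (not isolated), via Michael adduct 15 (not isolated)
Conditions: LiN(i-Pr)2 (1.05 equiv), THF, −78 °C; 13 (1.3 equiv), −78 °C; t-BuOH (1.0 equiv), −78 °C; LiN(i-Pr)2 (2.2 equiv), −78 → 0 °C; 1 M HCl
Reagents that add atoms: none
Why: LiN(i-Pr)2 converts 11 into the planar enolate 14, which adds 1,4 to the unsubstituted methylene terminus of 13 on the face anti to the tert-butyl group (C3–C4 bond), and protonation gives keto lactone 15. Kinetic re-enolisation on the methyl side then lets C6 attack the activated acetal-lactone carbonyl in a 6-exo-trig Claisen (Dieckmann-type) closure of ring A (C5–C6 bond); the tetrahedral intermediate expels a hemiacetal alkoxide that sheds pivalaldehyde, and deprotonation of the 1,3-dione makes the sequence irreversible. The closest known reaction types are conjugate additions of 2-tert-butyl-1,3-dioxolan-4-one enolates with self-regeneration of the stereocentre and Michael–Claisen annulations of ester enolates with vinyl ketones to cyclohexane-1,3-diones. The new stereocentre C4 is controlled by the (2R) acetal carbon, itself relayed from the malate carbinol, so that C3 takes the place of the former hydrogen (4R in 16); C7 is untouched and C2 arises as an inconsequential epimer pair. The step needs facial selectivity, secured by the tert-butyl group on the rigid five-membered enolate, 1,4- over 1,2-addition, secured by the fully substituted enolate and the unhindered enone terminus, and C- over O-acylation, secured by generating the methyl-side enolate, whose oxygen cannot reach the lactone carbonyl.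

Step 10
Reactants: 16 (4R)-4-hydroxy-4-[(2R)-1-(3-methoxy-4-triisopropylsilyloxyphenyl)propan-2-yl]-6-(prop-2-en-1-yl)cyclohexane-1,3-dione
Product: 17 (4R)-4-hydroxy-3-methoxy-4-[(2R)-1-(3-methoxy-4-triisopropylsilyloxyphenyl)propan-2-yl]-6-(prop-2-en-1-yl)cyclohex-2-en-1-one (C6 epimers; the methyl enol ether on ring-A C5)
Conditions: Me3SiCHN2, MeOH–toluene, 0 → 23 °C; chromatography
Reagents that add atoms: trimethylsilyldiazomethane, C[Si](C)(C)C=[N+]=[N-]
Why: Diazoalkane O-methylation of the enolised 1,3-dione (a vinylogous acid) is fast and leaves the tertiary alcohol alone; both enol oxygens can react, so 17 is separated from its C1-methoxy isomer, which mild aqueous acid returns to 16 for recycling.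

Step 11
Reactants: 17 (4R)-4-hydroxy-3-methoxy-4-[(2R)-1-(3-methoxy-4-triisopropylsilyloxyphenyl)propan-2-yl]-6-(prop-2-en-1-yl)cyclohex-2-en-1-one
Product: 19 (4S)-4-hydroxy-5-methoxy-4-[(2R)-1-(3-methoxy-4-triisopropylsilyloxyphenyl)propan-2-yl]-2-(prop-2-en-1-yl)cyclohexa-2,5-dien-1-one, via phenylselanyl ketone 18 (not isolated)
Conditions: LiN(i-Pr)2 (2.2 equiv), THF, −78 °C; PhSeBr, −78 °C; AcOH; then H2O2 (30 %), pyridine, CH2Cl2, 0 → 23 °C
Reagents that add atoms: none
Why: Selenenylation of the alkoxide–enolate dianion at C2 (the only enolisable position) followed by selenoxide syn-elimination into the ring, where a cis hydrogen on C3 is always available, should give the cross-conjugated dienone; C4 is untouched and the C2 epimers converge.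

Step 12
Reactants: 19 (4S)-4-hydroxy-5-methoxy-4-[(2R)-1-(3-methoxy-4-triisopropylsilyloxyphenyl)propan-2-yl]-2-(prop-2-en-1-yl)cyclohexa-2,5-dien-1-one
Product: 20 (4S)-4,5-dimethoxy-4-[(2R)-1-(3-methoxy-4-triisopropylsilyloxyphenyl)propan-2-yl]-2-(prop-2-en-1-yl)cyclohexa-2,5-dien-1-one
Conditions: NaH, MeI (excess), THF–DMF (10:1), 0 → 23 °C
Reagents that add atoms: iodomethane, CI
Why: Williamson etherification of the tertiary alkoxide; at this stage the molecule has no enolisable C–H, so the hydroxyl is the only acidic site and C-methylation cannot compete.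

Step 13
Reactants: 20 (4S)-4,5-dimethoxy-4-[(2R)-1-(3-methoxy-4-triisopropylsilyloxyphenyl)propan-2-yl]-2-(prop-2-en-1-yl)cyclohexa-2,5-dien-1-one
Product: 21 (4S)-4-[(2R)-1-(4-hydroxy-3-methoxyphenyl)propan-2-yl]-4,5-dimethoxy-2-(prop-2-en-1-yl)cyclohexa-2,5-dien-1-one (target)
Conditions: Bu4NF, AcOH, THF, 0 °C
Reagents that add atoms: none
Why: Fluoride-induced cleavage of the aryl silyl ether, buffered with acetic acid so that the vinylogous ester and the dienone are not exposed to basic fluoride or phenoxide.

Compound list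
1 | diethyl (2R)-2-hydroxybutanedioate (diethyl (R)-malate) | CCOC(=O)C[C@@H](O)C(=O)OCC | starting material
2 | diethyl (2R,3S)-2-hydroxy-3-methylbutanedioate | CCOC(=O)[C@@H](C)[C@@H](O)C(=O)OCC | intermediate
3 | (2R,3S)-2-hydroxy-3-methylbutanedioic acid | OC(=O)[C@@H](C)[C@@H](O)C(=O)O | intermediate
4 | 2,2-dimethylpropanal (pivalaldehyde) | CC(C)(C)C=O | starting material
5 | (2S)-2-[(2R,4R)-2-tert-butyl-5-oxo-1,3-dioxolan-4-yl]propanoic acid (cis) | CC(C)(C)[C@@H]1O[C@H]([C@H](C)C(=O)O)C(=O)O1 | intermediate
6 | (2R,5R)-2-tert-butyl-5-[(2R)-1-hydroxypropan-2-yl]-1,3-dioxolan-4-one | CC(C)(C)[C@@H]1O[C@H]([C@H](C)CO)C(=O)O1 | intermediate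
7 | (2R,5R)-2-tert-butyl-5-[(2S)-1-iodopropan-2-yl]-1,3-dioxolan-4-one | CC(C)(C)[C@@H]1O[C@H]([C@H](C)CI)C(=O)O1 | intermediate
8 | 4-bromo-2-methoxyphenol | COc1cc(Br)ccc1O | starting material
9 | (4-bromo-2-methoxyphenoxy)tri(propan-2-yl)silane | COc1cc(Br)ccc1O[Si](C(C)C)(C(C)C)C(C)C | intermediate
10 | {(2S)-2-[(2R,4R)-2-tert-butyl-5-oxo-1,3-dioxolan-4-yl]propyl}zinc iodide | CC(C)(C)[C@@H]1O[C@H]([C@H](C)C[Zn]I)C(=O)O1 | intermediate (not isolated)
11 | (2R,5R)-2-tert-butyl-5-[(2R)-1-(3-methoxy-4-triisopropylsilyloxyphenyl)propan-2-yl]-1,3-dioxolan-4-one (cis) | CC(C)(C)[C@@H]1O[C@H]([C@H](C)Cc2ccc(O[Si](C(C)C)(C(C)C)C(C)C)c(OC)c2)C(=O)O1 | intermediate (key-step precursor)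
12 | hex-5-en-2-one | CC(=O)CCC=C | starting material
13 | 3-methylidenehex-5-en-2-one | CC(=O)C(=C)CC=C | intermediate (key-step precursor)
14 | lithium enolate of 11 (lithium (2R)-2-tert-butyl-5-substituted 1,3-dioxol-4-olate) | CC(C)(C)[C@@H]1OC([C@H](C)Cc2ccc(O[Si](C(C)C)(C(C)C)C(C)C)c(OC)c2)=C(O[Li])O1 | intermediate (not isolated)
15 | (2R,5R)-5-(2-acetylpent-4-en-1-yl)-2-tert-butyl-5-[(2R)-1-(3-methoxy-4-triisopropylsilyloxyphenyl)propan-2-yl]-1,3-dioxolan-4-one (epimers at the acetyl-bearing carbon) | CC(C)(C)[C@@H]1O[C@](CC(CC=C)C(C)=O)([C@H](C)Cc2ccc(O[Si](C(C)C)(C(C)C)C(C)C)c(OC)c2)C(=O)O1 | intermediate (not isolated)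
16 | (4R)-4-hydroxy-4-[(2R)-1-(3-methoxy-4-triisopropylsilyloxyphenyl)propan-2-yl]-6-(prop-2-en-1-yl)cyclohexane-1,3-dione (C6 epimers) | C=CCC1C[C@@](O)([C@H](C)Cc2ccc(O[Si](C(C)C)(C(C)C)C(C)C)c(OC)c2)C(=O)CC1=O | intermediate (key-step product)
17 | (4R)-4-hydroxy-3-methoxy-4-[(2R)-1-(3-methoxy-4-triisopropylsilyloxyphenyl)propan-2-yl]-6-(prop-2-en-1-yl)cyclohex-2-en-1-one (C6 epimers) | C=CCC1C[C@@](O)([C@H](C)Cc2ccc(O[Si](C(C)C)(C(C)C)C(C)C)c(OC)c2)C(OC)=CC1=O | intermediate
18 | (4R)-4-hydroxy-3-methoxy-4-[(2R)-1-(3-methoxy-4-triisopropylsilyloxyphenyl)propan-2-yl]-6-(phenylselanyl)-6-(prop-2-en-1-yl)cyclohex-2-en-1-one (C6 epimers) | C=CCC1([Se]c3ccccc3)C[C@@](O)([C@H](C)Cc2ccc(O[Si](C(C)C)(C(C)C)C(C)C)c(OC)c2)C(OC)=CC1=O | intermediate (not isolated)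
19 | (4S)-4-hydroxy-5-methoxy-4-[(2R)-1-(3-methoxy-4-triisopropylsilyloxyphenyl)propan-2-yl]-2-(prop-2-en-1-yl)cyclohexa-2,5-dien-1-one | C=CCC1=C[C@@](O)([C@H](C)Cc2ccc(O[Si](C(C)C)(C(C)C)C(C)C)c(OC)c2)C(OC)=CC1=O | intermediate
20 | (4S)-4,5-dimethoxy-4-[(2R)-1-(3-methoxy-4-triisopropylsilyloxyphenyl)propan-2-yl]-2-(prop-2-en-1-yl)cyclohexa-2,5-dien-1-one | C=CCC1=C[C@@](OC)([C@H](C)Cc2ccc(O[Si](C(C)C)(C(C)C)C(C)C)c(OC)c2)C(OC)=CC1=O | intermediate
21 | (4S)-4-[(2R)-1-(4-hydroxy-3-methoxyphenyl)propan-2-yl]-4,5-dimethoxy-2-(prop-2-en-1-yl)cyclohexa-2,5-dien-1-one | C=CCC1=C[C@@](OC)([C@H](C)Cc2ccc(O)c(OC)c2)C(OC)=CC1=O | target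

Total step count: 13.
Longest linear sequence: 11 steps (steps 1, 2, 3, 4, 5, 7, 9, 10, 11, 12, 13).

Steps most likely to fail

1. Step 9 (key step). The hindered enolate 14 may act as a base toward the enolisable, polymerisation-prone enone, so that proton transfer and oligomerisation replace conjugate addition. Alternatively a ketone enolate may close on the lactone through oxygen. The fallback sets out from 11. The enolate is trapped with Me3SiCl to give the silyl ketene acetal F1. F1 is added to 13 in a TiCl4-promoted Mukaiyama–Michael reaction (CH2Cl2, −78 °C), again anti to tert-butyl, so that no basic enolate meets the enone. Aqueous work-up gives keto lactone 15 as an isolated compound. A separate Claisen closure through the kinetic methyl enolate (LiN(i-Pr)2, 2.2 equiv, THF, −78 → 0 °C) rejoins the route at 16.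

2. Step 10. O-Methylation may be poorly regioselective and fall mainly on the less hindered C1 enol oxygen. The fallback sets out from 16 and sets the regiochemistry by steric control of attack at carbon instead of alkylation at oxygen. Acid-catalysed etherification (MeOH, HC(OMe)3, cat. TsOH), in which methanol attacks the less hindered C1 carbonyl, is used deliberately to make the C1-methoxy isomer F2. O-Methylation of its vinylogous-ester carbonyl with Me3OBF4 (CH2Cl2, 0 °C) gives the 1,5-dimethoxycyclohexenylium tetrafluoroborate F3. Quenching into cold aqueous NaHCO3 should hydrate the less hindered C1 terminus of this cation and expel methanol. That leaves the methoxy group on C5 and rejoins the route at 17.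

3. Step 11. The selenoxide may eliminate toward the allylic side-chain CH2 and give an exocyclic diene instead of the ring double bond, or benzeneselenenic acid may add to the terminal alkene. The fallback sets out from 17. LiN(i-Pr)2 and Me3SiCl give the bis(trimethylsilyl) dienol ether F4. Saegusa–Ito oxidation with Pd(OAc)2 in MeCN, in which β-hydride elimination from the palladium enolate takes place within the ring, gives the silyl-protected dienone F5. Citric acid in MeOH removes the tertiary trimethylsilyl ether and rejoins the route at 19.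

Further compounds
F1 | step 9 | {[(2R)-2-tert-butyl-5-[(2R)-1-(3-methoxy-4-triisopropylsilyloxyphenyl)propan-2-yl]-1,3-dioxol-4-yl]oxy}trimethylsilane (silyl ketene acetal of 11) | CC(C)(C)[C@@H]1OC([C@H](C)Cc2ccc(O[Si](C(C)C)(C(C)C)C(C)C)c(OC)c2)=C(O[Si](C)(C)C)O1
F2 | step 10 | (6R)-6-hydroxy-3-methoxy-6-[(2R)-1-(3-methoxy-4-triisopropylsilyloxyphenyl)propan-2-yl]-4-(prop-2-en-1-yl)cyclohex-2-en-1-one (C4 epimers; methyl enol ether on ring-A C1) | C=CCC1C[C@@](O)([C@H](C)Cc2ccc(O[Si](C(C)C)(C(C)C)C(C)C)c(OC)c2)C(=O)C=C1OC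
F3 | step 10 | O-methylated F2, the 1,5-dimethoxycyclohexenylium tetrafluoroborate (ring-A numbering: OMe on C1 and C5, allyl cation C1–C6–C5) | C=CCC1C[C@@](O)([C@H](C)Cc2ccc(O[Si](C(C)C)(C(C)C)C(C)C)c(OC)c2)C(OC)=CC1=[O+]C.F[B-](F)(F)F
F4 | step 11 | bis(trimethylsilyl) ether of 17 (C4–OSiMe3 and the C1–OSiMe3 dienol ether C1=C2) | C=CCC1=C(O[Si](C)(C)C)C=C(OC)[C@](O[Si](C)(C)C)([C@H](C)Cc2ccc(O[Si](C(C)C)(C(C)C)C(C)C)c(OC)c2)C1
F5 | step 11 | (4S)-5-methoxy-4-[(2R)-1-(3-methoxy-4-triisopropylsilyloxyphenyl)propan-2-yl]-2-(prop-2-en-1-yl)-4-(trimethylsilyloxy)cyclohexa-2,5-dien-1-one | C=CCC1=C[C@@](O[Si](C)(C)C)([C@H](C)Cc2ccc(O[Si](C(C)C)(C(C)C)C(C)C)c(OC)c2)C(OC)=CC1=O
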